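(The readings were generated by integration for substances that don't exist.)

- Two constants came out of the earlier runs. Up to their 25.0 s readings, substrate had fallen at an average of 0.0187 s⁻¹ in the alpha run and 0.0311 s⁻¹ in the eta run. Drawn straight against charged [reagent], that gave a slope of 0.00906 M⁻¹ s⁻¹ and a remainder of 0.0103 s⁻¹ that needed no reagent. Both are readings and carry their scatter.

common to all: substrate 0.85 M
- alpha: reagent 1.1 equiv; run made earlier
- eta: reagent 2.7 equiv; run made earlier
- Sunday's: reagent 1.50 equiv; time 4.0 min
- Friday's: reagent 0.800 equiv; time 4.0 min
- Saturday's: reagent 2.00 equiv; time 4.0 min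

| run | time / s | triple product / % | bis adduct / % | substrate / % |
|---|---|---|---|---|
| alpha | 10.0 | 0 | 1.1 | 83.0 |
| alpha | 25.0 | 0 | 5.1 | 62.6 |
| alpha | 40.0 | 3.6 | 4.6 | 49.4 |
| alpha | 60.0 | 1.9 | 7.8 | 36.8 |
| alpha | 90.0 | 3.0 | 11.1 | 28.2 |
| alpha | 120 | 4.6 | 12.6 | 20.2 |
| eta | 10.0 | 0 | 5.2 | 70.1 |
| eta | 25.0 | 3.3 | 10.6 | 46.0 |
| eta | 40.0 | 8.7 | 14.8 | 32.1 |
| eta | 60.0 | 15.6 | 18.3 | 22.8 |
| eta | 90.0 | 26.5 | 17.0 | 13.7 |
| eta | 120 | 35.4 | 14.5 | 11.5 |

(each reading ± 1 percentage point)

- which of these holds the largest part of the substrate at the end of Sunday's (triple product / bis adduct / mono adduct / substrate)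
- which of these holds the largest part of the substrate at the end of Friday's (triple product / bis adduct / mono adduct / substrate)
- which of these holds the largest part of the substrate at the end of Saturday's (triple product / bis adduct / mono adduct / substrate)
- amount of triple product at the end of Saturday's, in percent of the substrate charged



- I followed one substrate molecule to its first fork. For Saturday's flask, [reagent] of 1.70 M gave 1.50 for the fork ratio, slope times [reagent] over the remainder, a selectivity factor.
- So I reckoned that 40.0 % of the substrate leaving Saturday's at the start would take the reagent-free way.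
- Friday's started at a ratio of 0.600, lower than Saturday's, so I left word not to trim the reagent.
- The forecast gave mono adduct for Sunday's, mono adduct for Friday's, mono adduct for Saturday's and 33 % triple product on Saturday's, holding that “Substrate therefore goes to mono first”. I differed on Friday's: below a ratio of one, I would not have put mono adduct first.
- Saturday's gave 33.9 % triple product. Of the four species asked about, triple product led there, triple product led in Sunday's and substrate led in Friday's. Saturday's held 28.1 % homo dimer, each counting as two substrate. Its fork ratio above one goes with less homo dimer than adducts and side product together.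

    reagent + bis adduct → triple product (k = 0.0150 M⁻¹ s⁻¹)
    reagent + mono adduct → bis adduct (k = 0.0210 M⁻¹ s⁻¹)
    2 substrate → homo dimer (k = 0.00740 M⁻¹ s⁻¹)
    substrate + reagent → mono adduct (k = 0.0110 M⁻¹ s⁻¹)
    mono adduct → side product (k = 0.00940 s⁻¹)

- For the neighbour flask with 0.800 equiv of reagent, the ratio of 0.600 pointed the other way, towards homo dimer. The computed flask held 47.9 % homo dimer, more than adducts and side product together.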